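**Retrosynthetic overview**

1. Numbering follows 5H-cyclopenta[c]pyridine (N2; C4a/C7a ring fusion; C5 = C(OH)CO2Me, C6 = C(OH)Me, C7 = C=O). Last disconnection: the C5 hydroxyl and C5 methyl ester are released together by methanolysis of a spiro 1,3-dioxolan-4-one, a temporary ring whose tert-butyl acetal carbon is the only source of absolute control for C5 and C6.
2. Key disconnection: the cyclopentanone ring is cut at C4a–C5 and C6–C7, giving 4-chloro-6-dienylpyridine-3-carbaldehyde 6 and the enolisable 5-acetyl dioxolanone 11. In the forward direction an SNAr arylation is followed in the same flask by a carbene-catalysed crossed benzoin closure.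
3. Enabling feature: C4a is para to N2 and ortho to the C7 carbonyl carbon, so a chloride there is displaced by an enolate. C7(=O)–C6(OH)Me is an acyloin, so a formyl carbon at C7, made nucleophilic by a carbene, can add to a C6 methyl ketone. The C5–C6 pair is therefore a masked 2-hydroxyacetoacetate with C5 as enolate carbon and C6 as ketone carbon.
4. Side chain: Suzuki–Miyaura coupling at the C–Br bond of 6-bromo-4-chloropyridine-3-carbaldehyde with a dienylboronate made in two steps from (S)-2-methylbutan-1-ol. Compound 11 comes in four steps from O-benzyl-D-threonine.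
5. Ring order: pyridine ring bought; dioxolanone ring formed (step 5, temporary); cyclopentanone ring formed (step 8); dioxolanone ring opened (step 9).

Key step: step 8

Remark on the chemistry: "dienyl" below means (1E,3E,5S)-3,5-dimethylhepta-1,3-dien-1-yl. Compound 11 is enolisable at C5 and is used as its C5-epimer/enol mixture; only its acetal carbon C2 is stereodefined, and that is the centre that transmits chirality in step 8. Compounds 5 and 7 are taken to be catalogue compounds.

**Route**

Step 1
Reactants: 1 (S)-2-methylbutan-1-ol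
Product: 3 (2E,4S)-2,4-dimethylhex-2-enal, via (S)-2-methylbutanal 2 (not isolated)
Conditions: TEMPO (cat.), KBr (cat.), NaOCl, NaHCO3, CH2Cl2/H2O, 0 °C; dried organic phase, then Ph3P=C(CH3)CHO, CH2Cl2/toluene, 60 °C, closed vessel
Reagents that add atoms: 2-(triphenylphosphoranylidene)propanal, CC(C=O)=P(c1ccccc1)(c1ccccc1)c1ccccc1
Why: The buffered two-phase Anelli oxidation should give the α-branched aldehyde without enolisation, and the stabilised ylide then adds in a Wittig reaction to give the (E)-trisubstituted enal; the C4 stereocentre comes from the chiral pool.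

Step 2
Reactants: 3 (2E,4S)-2,4-dimethylhex-2-enal
Product: 4 2-[(1E,3E,5S)-3,5-dimethylhepta-1,3-dien-1-yl]-4,4,5,5-tetramethyl-1,3,2-dioxaborolane
Conditions: Cl2CHBpin, CrCl2 (excess), LiI, THF, rt
Reagents that add atoms: 2-(dichloromethyl)-4,4,5,5-tetramethyl-1,3,2-dioxaborolane, ClC(Cl)B1OC(C)(C)C(C)(C)O1
Why: In the Takai–Utimoto borylolefination the gem-dichromium species formed from the dichloromethylboronate and divalent chromium adds to the aldehyde and eliminates to the (E)-alkenylboronate, under neutral conditions that should leave the allylic stereocentre untouched.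

Step 3
Reactants: 4 dienylboronate; 5 6-bromo-4-chloropyridine-3-carbaldehyde
Product: 6 4-chloro-6-[(1E,3E,5S)-3,5-dimethylhepta-1,3-dien-1-yl]pyridine-3-carbaldehyde
Conditions: Pd(dppf)Cl2 (3 mol%), K3PO4, THF/H2O (10:1), 45 °C
Reagents that add atoms: none
Why: In this Suzuki–Miyaura coupling zerovalent palladium should insert into the C–Br bond next to the ring nitrogen much faster than into the C4–Cl bond, and transmetalation and reductive elimination retain the diene geometry.

Step 4
Reactants: 7 O-benzyl-D-threonine, (2R,3S)-2-amino-3-(benzyloxy)butanoic acid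
Product: 8 (2R,3S)-3-(benzyloxy)-2-hydroxybutanoic acid
Conditions: NaNO2, 1 M H2SO4, H2O, 0 °C → rt
Reagents that add atoms: water, O
Why: Diazotisation of the α-amino acid with carboxylate participation (α-lactone, double inversion) replaces NH2 by OH with net retention, so C2 stays (R).

Step 5
Reactants: 8 (2R,3S)-3-(benzyloxy)-2-hydroxybutanoic acid
Product: 9 (2R,5R)-5-[(1S)-1-(benzyloxy)ethyl]-2-tert-butyl-1,3-dioxolan-4-one (cis isomer)
Conditions: t-BuCHO, p-TsOH·H2O (cat.), H2SO4 (cat.), pentane, reflux, Dean–Stark trap; minor trans isomer removed by crystallisation or chromatography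
Reagents that add atoms: pivalaldehyde, CC(C)(C)C=O
Why: Acid-catalysed acetalisation of an α-hydroxy acid with pivalaldehyde under equilibrating conditions places the tert-butyl group cis to the C5 side chain, so the existing (5R) centre sets the new acetal carbon as (2R).

Step 6
Reactants: 9 cis-dioxolanone benzyl ether
Product: 10 (2R,5R)-2-tert-butyl-5-[(1S)-1-hydroxyethyl]-1,3-dioxolan-4-one
Conditions: H2 (1 atm), Pd/C (10 wt% Pd), EtOAc, rt
Reagents that add atoms: none
Why: Neutral hydrogenolysis of the benzyl ether should leave the acylal ring and all stereocentres intact.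

Step 7
Reactants: 10 hydroxyethyl dioxolanone
Product: 11 (2R)-5-acetyl-2-tert-butyl-1,3-dioxolan-4-one
Conditions: Dess–Martin periodinane, CH2Cl2, 0 °C → rt; used without chromatography
Reagents that add atoms: none
Why: Dess–Martin oxidation of the secondary alcohol gives the β-keto acylal under non-basic conditions; C5 becomes enolisable as intended, while the acetal carbon C2 is unaffected and now holds all the stereochemical information.

Step 8
Reactants: 6 4-chloro-6-dienylpyridine-3-carbaldehyde; 11 (2R)-5-acetyl-2-tert-butyl-1,3-dioxolan-4-one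
Product: 13 (2'R,5R,6S)-2'-tert-butyl-3-dienyl-6-hydroxy-6-methylspiro[cyclopenta[c]pyridine-5,4'-[1,3]dioxolane]-5',7(6H)-dione, via SNAr keto-aldehyde 12 (not isolated)
Conditions: Cs2CO3 (1.3 equiv), 4 Å MS, MeCN, 0 °C → rt; then, same flask, 2-(pentafluorophenyl)-6,7-dihydro-5H-pyrrolo[2,1-c][1,2,4]triazol-2-ium tetrafluoroborate (10 mol%), rt, Ar
Reagents that add atoms: none
Why: The caesium enolate of 11 attacks C4 of 6, which is para to the ring nitrogen and ortho to the formyl group, through a Meisenheimer adduct and loses chloride (SNAr C-arylation of a β-keto ester-type enolate); it enters anti to the tert-butyl group on the acetal carbon, so this temporary centre fixes the new quaternary carbon as (R) in 12. The carbene released from the triazolium salt then adds to the formyl group of 12, and the resulting Breslow intermediate, an acyl anion equivalent, attacks the methyl ketone in a 5-exo-trig closure that forms the cyclopentanone ring; the closest known reaction is the intramolecular crossed aldehyde–ketone benzoin cyclisation catalysed by triazolium carbenes. The carbinol carbon is controlled by the spiro dioxolanone: in the dipole-minimised (Cornforth-type) arrangement the ketone C=O points away from the ring oxygen on C5 and lies beside the lactone carbonyl, so the methyl group ends up next to the small ring oxygen and the hydroxyl on the lactone-carbonyl side, which is the (6S), trans-dioxygenated isomer. Because benzoin addition is reversible under the carbene, this isomer, in which the hydroxyl can hydrogen-bond to the lactone carbonyl, should also be favoured thermodynamically. The step needs C- over O-arylation (favoured by the soft, doubly stabilised enolate and irreversible C–C bond formation), attack on the ketone and not on the lactone carbonyl (secured by the higher electrophilicity of the α-oxygenated ketone), and benzoin closure faster than aldol reaction of the acetyl methyl group (expected from the weak carbonate base and fast carbene addition to the electron-poor aldehyde). Site selectivity in the arylation is not an issue because 6 carries a single leaving group.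

Step 9
Reactants: 13 spiro-dioxolanone acyloin
Product: 14 methyl (5R,6S)-3-[(1E,3E,5S)-3,5-dimethylhepta-1,3-dien-1-yl]-5,6-dihydroxy-6-methyl-7-oxo-6,7-dihydro-5H-cyclopenta[c]pyridine-5-carboxylate (CNP0086933.1)
Conditions: HCl in MeOH (1.25 M), 0 °C → 40 °C; NaHCO3 work-up
Reagents that add atoms: methanol, CO
Why: Acid-catalysed methanolysis of the acylal (transesterification with loss of pivalaldehyde) unmasks the methyl ester and the C5 hydroxyl at once, and because no alkoxide is formed the retro-aldol pathway that could scramble C5 and C6 stays closed.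

**Compound list**

1 | (S)-2-methylbutan-1-ol | CC[C@H](C)CO | starting material
2 | (S)-2-methylbutanal | CC[C@H](C)C=O | intermediate
3 | (2E,4S)-2,4-dimethylhex-2-enal | CC[C@H](C)/C=C(C)/C=O | intermediate
4 | 2-[(1E,3E,5S)-3,5-dimethylhepta-1,3-dien-1-yl]-4,4,5,5-tetramethyl-1,3,2-dioxaborolane | CC[C@H](C)/C=C(C)/C=C/B1OC(C)(C)C(C)(C)O1 | intermediate
5 | 6-bromo-4-chloropyridine-3-carbaldehyde | O=Cc1cnc(Br)cc1Cl | starting material
6 | 4-chloro-6-[(1E,3E,5S)-3,5-dimethylhepta-1,3-dien-1-yl]pyridine-3-carbaldehyde | CC[C@H](C)/C=C(C)/C=C/c1cc(Cl)c(C=O)cn1 | intermediate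
7 | O-benzyl-D-threonine, (2R,3S)-2-amino-3-(benzyloxy)butanoic acid | C[C@H](OCc1ccccc1)[C@@H](N)C(=O)O | starting material
8 | (2R,3S)-3-(benzyloxy)-2-hydroxybutanoic acid | C[C@H](OCc1ccccc1)[C@@H](O)C(=O)O | intermediate
9 | (2R,5R)-5-[(1S)-1-(benzyloxy)ethyl]-2-tert-butyl-1,3-dioxolan-4-one | C[C@H](OCc1ccccc1)[C@H]1O[C@@H](C(C)(C)C)OC1=O | intermediate
10 | (2R,5R)-2-tert-butyl-5-[(1S)-1-hydroxyethyl]-1,3-dioxolan-4-one | C[C@H](O)[C@H]1O[C@@H](C(C)(C)C)OC1=O | intermediate
11 | (2R)-5-acetyl-2-tert-butyl-1,3-dioxolan-4-one (C5 epimers/enol) | CC(=O)C1O[C@@H](C(C)(C)C)OC1=O | intermediate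
12 | (2R,5R)-5-acetyl-2-tert-butyl-5-{2-[(1E,3E,5S)-3,5-dimethylhepta-1,3-dien-1-yl]-5-formylpyridin-4-yl}-1,3-dioxolan-4-one | CC(=O)[C@@]1(c2cc(/C=C/C(C)=C/[C@@H](C)CC)ncc2C=O)O[C@@H](C(C)(C)C)OC1=O | intermediate
13 | (2'R,5R,6S)-2'-tert-butyl-3-[(1E,3E,5S)-3,5-dimethylhepta-1,3-dien-1-yl]-6-hydroxy-6-methylspiro[cyclopenta[c]pyridine-5,4'-[1,3]dioxolane]-5',7(6H)-dione | C[C@@]1(O)C(=O)c2cnc(/C=C/C(C)=C/[C@@H](C)CC)cc2[C@@]13O[C@@H](C(C)(C)C)OC3=O | intermediate
14 | methyl (5R,6S)-3-[(1E,3E,5S)-3,5-dimethylhepta-1,3-dien-1-yl]-5,6-dihydroxy-6-methyl-7-oxo-6,7-dihydro-5H-cyclopenta[c]pyridine-5-carboxylate | CC[C@H](C)/C=C(C)/C=C/c1cc2c(cn1)C(=O)[C@@](C)(O)[C@@]2(O)C(=O)OC | target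

**Step count and risks**

Total step count: 9. Longest linear sequence: 6 steps (steps 4, 5, 6, 7, 8, 9, from O-benzyl-D-threonine).

Steps most likely to fail:

1. Step 8. Arylation at the fully substituted enolate carbon may be slow enough for O-arylation or aldol condensation of the acetyl group onto the aldehyde to compete, and facial discrimination at the ketone in the benzoin closure rests on substrate control alone. The fallback sets out from 6 and rejoins the route at 14; it introduces the C5 oxygen after ring closure and takes absolute control from a chiral carbene. Compound 6 is arylated with methyl acetoacetate (K2CO3, DMF, rt) to methyl 2-(2-dienyl-5-formylpyridin-4-yl)-3-oxobutanoate F1, in which the arylated carbon is enolised. An enantioselective intramolecular crossed benzoin cyclisation with an aminoindanol-derived chiral N-mesityl triazolium chloride (the antipode that gives the 6S carbinol, catalytic Et3N, THF) should then give methyl (6S)-3-dienyl-6-hydroxy-6-methyl-7-oxo-6,7-dihydro-5H-cyclopenta[c]pyridine-5-carboxylate F2 as C5 epimers, both usable. Silylation (Et3SiOTf, 2,6-lutidine, CH2Cl2) gives methyl (6S)-3-dienyl-6-methyl-7-oxo-6-(triethylsilyloxy)-6,7-dihydro-5H-cyclopenta[c]pyridine-5-carboxylate F3. Enolisation at C5 (KN(SiMe3)2, THF, −78 °C) and oxidation with 2-(phenylsulfonyl)-3-phenyloxaziridine, expected anti to the silyloxy group, gives methyl (5R,6S)-3-dienyl-5-hydroxy-6-methyl-7-oxo-6-(triethylsilyloxy)-6,7-dihydro-5H-cyclopenta[c]pyridine-5-carboxylate F4, quenched cold to avoid retro-aldol equilibration. HF·pyridine in THF removes the silyl group to give 14.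

2. Step 9. Acidolytic opening of the hindered acylal may stall at the hydroxy acid, or prolonged acid may add methanol across the protonated dienylpyridine; basic methanolysis is excluded because the C5 alkoxide can undergo retro-aldol scrambling. The fallback sets out from 13 and rejoins the route at 14 by neutral hydrolysis and separate esterification. Me3SnOH in 1,2-dichloroethane at 70 °C opens the dioxolanone with loss of pivalaldehyde to (5R,6S)-3-dienyl-5,6-dihydroxy-6-methyl-7-oxo-6,7-dihydro-5H-cyclopenta[c]pyridine-5-carboxylic acid F5. Trimethylsilyldiazomethane in toluene/MeOH at 0 °C then gives 14.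

3. Step 3. Site selectivity in oxidative addition may erode (C4–Cl versus C6–Br), the activated C4 chloride may be displaced by aqueous base, and the dienylboronate may protodeboronate. The fallback sets out from 3 and rejoins the route at 6 through a base-free Stille coupling. Enal 3 is converted by chromium-mediated stannylolefination (Bu3SnCHBr2, CrCl2, LiI, THF/DMF, rt) into tributyl[(1E,3E,5S)-3,5-dimethylhepta-1,3-dien-1-yl]stannane F6. This is coupled with 5 (Pd(PPh3)4, toluene, 80 °C) at the C–Br bond to give 6.

**Further compounds**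

F1 | step 8 | methyl 2-{2-[(1E,3E,5S)-3,5-dimethylhepta-1,3-dien-1-yl]-5-formylpyridin-4-yl}-3-oxobutanoate | CC(=O)C(C(=O)OC)c1cc(/C=C/C(C)=C/[C@@H](C)CC)ncc1C=O
F2 | step 8 | methyl (6S)-3-[(1E,3E,5S)-3,5-dimethylhepta-1,3-dien-1-yl]-6-hydroxy-6-methyl-7-oxo-6,7-dihydro-5H-cyclopenta[c]pyridine-5-carboxylate (C5 epimers) | COC(=O)C1c2cc(/C=C/C(C)=C/[C@@H](C)CC)ncc2C(=O)[C@@]1(C)O
F3 | step 8 | methyl (6S)-3-[(1E,3E,5S)-3,5-dimethylhepta-1,3-dien-1-yl]-6-methyl-7-oxo-6-(triethylsilyloxy)-6,7-dihydro-5H-cyclopenta[c]pyridine-5-carboxylate (C5 epimers) | COC(=O)C1c2cc(/C=C/C(C)=C/[C@@H](C)CC)ncc2C(=O)[C@@]1(C)O[Si](CC)(CC)CC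
F4 | step 8 | methyl (5R,6S)-3-[(1E,3E,5S)-3,5-dimethylhepta-1,3-dien-1-yl]-5-hydroxy-6-methyl-7-oxo-6-(triethylsilyloxy)-6,7-dihydro-5H-cyclopenta[c]pyridine-5-carboxylate | COC(=O)[C@@]1(O)c2cc(/C=C/C(C)=C/[C@@H](C)CC)ncc2C(=O)[C@@]1(C)O[Si](CC)(CC)CC
F5 | step 9 | (5R,6S)-3-[(1E,3E,5S)-3,5-dimethylhepta-1,3-dien-1-yl]-5,6-dihydroxy-6-methyl-7-oxo-6,7-dihydro-5H-cyclopenta[c]pyridine-5-carboxylic acid | CC[C@H](C)/C=C(C)/C=C/c1cc2c(cn1)C(=O)[C@@](C)(O)[C@@]2(O)C(=O)O
F6 | step 3 | tributyl[(1E,3E,5S)-3,5-dimethylhepta-1,3-dien-1-yl]stannane | CC[C@H](C)/C=C(C)/C=C/[Sn](CCCC)(CCCC)CCCC
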